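**Retrosynthetic overview**

- The target comes from its hexabenzyl ether by Lewis-acid debenzylation in the last step.
- Both five-membered rings and all four stereocentres are made in one flask from an achiral tris-phenol tetraene with chiral phosphoric acids: first the O–C2 bond (dihydrofuran ring), then the C3–C3a bond (cyclopentane ring of the indane), each by 1,6-addition to a para-quinone methide tautomer.
- The benzylidene geometry is fixed beforehand on a 1,1-dibromoalkene: trans-selective Suzuki coupling (dienyl arm), then a second Suzuki coupling (aryl cis to the central ring).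
- Both stilbenyl arms come from one alkenyl boronate, used twice, made from 3',5'-bis(benzyloxy)acetophenone (α-arylation, enol triflate, borylation); the core is 3-bromo-4-hydroxybenzaldehyde.
- All six benzene rings come from commercial materials; no ring is closed before the key step.

Assumption: which hand of the chiral phosphoric acid gives which ring configuration is not known for these closures; in step 10 the hand that gives the drawn configuration is meant, to be checked on a small scale and settled independently for each closure (both enantiomers are commercial).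

**Route**

Step 1
Reactants: 1 3',5'-bis(benzyloxy)acetophenone; 2 (4-bromophenoxy)triisopropylsilane
Product: 3 1-[3,5-bis(benzyloxy)phenyl]-2-[4-(triisopropylsilyloxy)phenyl]ethan-1-one
Conditions: Pd2(dba)3 (1 mol %), Xantphos (2.4 mol %), NaOtBu, THF/toluene, 70 °C
Reagents that add atoms: none
Why: Palladium-catalysed α-arylation of the methyl ketone enolate with the aryl bromide (Buchwald–Hartwig type ketone arylation) stops at the mono-arylated deoxybenzoin because the more acidic product enolate is the poorer nucleophile, and no stereocentre is formed.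

Step 2
Reactants: 3 1-[3,5-bis(benzyloxy)phenyl]-2-[4-(triisopropylsilyloxy)phenyl]ethan-1-one
Product: 4 (Z)-1-[3,5-bis(benzyloxy)phenyl]-2-[4-(triisopropylsilyloxy)phenyl]ethenyl trifluoromethanesulfonate (triflate oxygen cis to the silyloxyphenyl ring)
Conditions: KN(SiMe3)2, THF, −78 °C; then PhNTf2, −78 to 0 °C
Reagents that add atoms: N-phenylbis(trifluoromethanesulfonimide), O=S(=O)(N(c1ccccc1)S(=O)(=O)C(F)(F)F)C(F)(F)F
Why: Kinetic deprotonation of the benzyl aryl ketone gives the Z(O)-enolate, which is O-sulfonylated (enol triflate formation), and the geometry of this alkene is of no consequence later because both of its carbons become sp3 in step 10.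

Step 3
Reactants: 4 (Z)-enol triflate
Product: 5 2-{(E)-1-[3,5-bis(benzyloxy)phenyl]-2-[4-(triisopropylsilyloxy)phenyl]ethenyl}-4,4,5,5-tetramethyl-1,3,2-dioxaborolane (boron cis to the silyloxyphenyl ring)
Conditions: B2pin2, PdCl2(PPh3)2 (3 mol %), PPh3 (6 mol %), KOPh, toluene, 50 °C
Reagents that add atoms: bis(pinacolato)diboron, CC1(C)OB(OC1(C)C)B1OC(C)(C)C(C)(C)O1
Why: Miyaura borylation of an alkenyl triflate proceeds with retention of alkene geometry and gives the one nucleophile that later delivers both stilbenyl arms.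

Step 4
Reactants: 6 3-bromo-4-hydroxybenzaldehyde
Product: 7 3-bromo-4-(triisopropylsilyloxy)benzaldehyde
Conditions: iPr3SiCl, imidazole, DMF, 0 °C to rt
Reagents that add atoms: chlorotriisopropylsilane, CC(C)[Si](Cl)(C(C)C)C(C)C
Why: Silyl ether formation masks the acidic phenol for the ylide and cross-coupling steps with a group that leaves together with the other two silyl groups in step 9.

Step 5
Reactants: 7 3-bromo-4-(triisopropylsilyloxy)benzaldehyde; 5 alkenyl boronate
Product: 8 3-{(Z)-1-[3,5-bis(benzyloxy)phenyl]-2-[4-(triisopropylsilyloxy)phenyl]ethenyl}-4-(triisopropylsilyloxy)benzaldehyde (formyl-bearing ring cis to the silyloxyphenyl ring)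
Conditions: Pd(OAc)2 (3 mol %), SPhos (6 mol %), K3PO4, toluene/H2O (10:1), 80 °C
Reagents that add atoms: none
Why: Suzuki–Miyaura coupling of the ortho-hindered aryl bromide with the alkenyl boronate is enabled by the bulky biaryl phosphine, tolerates the aldehyde and retains the alkenyl geometry.

Step 6
Reactants: 8 aldehyde
Product: 9 {2-{(Z)-1-[3,5-bis(benzyloxy)phenyl]-2-[4-(triisopropylsilyloxy)phenyl]ethenyl}-4-(2,2-dibromoethenyl)phenoxy}triisopropylsilane
Conditions: CBr4, PPh3, Zn dust, CH2Cl2, 0 °C to rt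
Reagents that add atoms: carbon tetrabromide, BrC(Br)(Br)Br
Why: Ramirez dibromo-olefination (first stage of the Corey–Fuchs sequence) converts the aldehyde into the 1,1-dibromoalkene, and the zinc variant keeps the medium free of acid for the electron-rich triarylethene.

Step 7
Reactants: 9 1,1-dibromoalkene; 5 alkenyl boronate
Product: 10 {2-{(Z)-1-[3,5-bis(benzyloxy)phenyl]-2-[4-(triisopropylsilyloxy)phenyl]ethenyl}-4-{(1Z,3Z)-2-bromo-3-[3,5-bis(benzyloxy)phenyl]-4-[4-(triisopropylsilyloxy)phenyl]buta-1,3-dien-1-yl}phenoxy}triisopropylsilane (bromine cis to the central ring)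
Conditions: Pd(PPh3)4 (5 mol %), Cs2CO3, THF/H2O (5:1), 60 °C, slight excess of 5, dark
Reagents that add atoms: none
Why: Stereoselective Suzuki–Miyaura mono-coupling of a 1,1-dibromoalkene takes place at the less hindered C–Br bond trans to the aryl group, so the dienyl arm ends trans and the remaining bromine cis to the central ring.

Step 8
Reactants: 10 (1Z,3Z)-bromodiene; 11 3,5-bis(benzyloxy)phenylboronic acid
Product: 12 {2-{(Z)-1-[3,5-bis(benzyloxy)phenyl]-2-[4-(triisopropylsilyloxy)phenyl]ethenyl}-4-{(1E,3Z)-2,3-bis[3,5-bis(benzyloxy)phenyl]-4-[4-(triisopropylsilyloxy)phenyl]buta-1,3-dien-1-yl}phenoxy}triisopropylsilane (central ring cis to the aryl group on C2 of the diene)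
Conditions: Pd(OAc)2 (5 mol %), SPhos (10 mol %), K3PO4, toluene/H2O (10:1), 80 °C, dark
Reagents that add atoms: none
Why: Suzuki–Miyaura coupling of the remaining alkenyl bromide with retention places the bis(benzyloxy)phenyl ring cis to the central ring, which is the benzylidene geometry of the target (aryl cis to C7a of the later indane).

Step 9
Reactants: 12 tris-silyl ether
Product: 13 2-{(Z)-1-[3,5-bis(benzyloxy)phenyl]-2-(4-hydroxyphenyl)ethenyl}-4-{(1E,3Z)-2,3-bis[3,5-bis(benzyloxy)phenyl]-4-(4-hydroxyphenyl)buta-1,3-dien-1-yl}phenol (achiral tris-phenol)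
Conditions: Bu4NF, AcOH, THF, 0 °C, dark; used directly
Reagents that add atoms: none
Why: Fluoride-mediated cleavage of the three aryl silyl ethers, buffered with acetic acid so that no phenolate chemistry or acid-induced cyclisation occurs, frees exactly the three phenols that the next step needs while the benzyl ethers stay.

Step 10
Reactants: 13 tris-phenol
Product: 15 (1Z,2R,3R)-4,6-bis(benzyloxy)-2-[3,5-bis(benzyloxy)phenyl]-1-({(2S,3S)-3-[3,5-bis(benzyloxy)phenyl]-2-(4-hydroxyphenyl)-2,3-dihydro-1-benzofuran-5-yl}methylidene)-3-(4-hydroxyphenyl)-2,3-dihydro-1H-indene, via mono-cyclised dihydrobenzofuran diene 14 (not isolated)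
Conditions: a) 3,3'-bis(2,4,6-triisopropylphenyl)-1,1'-binaphthyl-2,2'-diyl hydrogen phosphate (3 mol %, the enantiomer that gives (2S,3S)-14), 4 Å MS, toluene/CH2Cl2 (1:1), 0.01 M, 0 °C, dark; b) then the same acid (15 mol %, enantiomer chosen separately for the (2R,3R)-indane of 15), 35 °C, same flask
Reagents that add atoms: none
Why: Proposed new method: the acid reversibly tautomerises each 4-hydroxystyrene unit to its para-quinone methide by protonation at the carbon that carries the 3,5-bis(benzyloxy)phenyl group, the central phenol adds to the first quinone methide in a 5-exo oxa-1,6-addition to give 14, and the dibenzyloxyarene then attacks the second one in a 5-exo Friedel–Crafts 1,6-addition, so that each chiral phosphate selects the face of its quinone methide (C2 of the dihydrobenzofuran S, C3 of the indane R) while the neighbouring methine equilibrates through the tautomerism and is fixed trans by the ring closure (C3 of the dihydrobenzofuran S, C2 of the indane R), the benzylidene geometry being safe once the central oxygen is an ether in 14; the closest known chemistry is the chiral phosphoric acid catalysed 1,6-addition to para-quinone methides generated in situ from 4-hydroxystyrenes, together with the quinone methide cyclisations of resveratrol oligomer chemistry.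

Step 11
Reactants: 15 hexabenzyl ether
Product: 16 (1Z,2R,3R)-1-{[(2S,3S)-3-(3,5-dihydroxyphenyl)-2-(4-hydroxyphenyl)-2,3-dihydro-1-benzofuran-5-yl]methylidene}-2-(3,5-dihydroxyphenyl)-3-(4-hydroxyphenyl)-2,3-dihydro-1H-indene-4,6-diol (CNP0184753.4)
Conditions: BCl3 (excess), pentamethylbenzene (excess), CH2Cl2, −78 °C, dark; then H2O/THF quench at −78 °C
Reagents that add atoms: none
Why: Lewis-acid debenzylation with BCl3 and pentamethylbenzene as a non-basic benzyl cation scavenger cleaves the six aryl benzyl ethers at −78 °C without hydrogen, so the benzylidene bond, the dihydrobenzofuran and the four stereocentres are left untouched.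

**Compound list**

1 | 3',5'-bis(benzyloxy)acetophenone | CC(=O)c1cc(OCc2ccccc2)cc(OCc2ccccc2)c1 | starting material
2 | (4-bromophenoxy)triisopropylsilane | CC(C)[Si](Oc1ccc(Br)cc1)(C(C)C)C(C)C | starting material
3 | 1-[3,5-bis(benzyloxy)phenyl]-2-[4-(triisopropylsilyloxy)phenyl]ethan-1-one | O=C(Cc1ccc(O[Si](C(C)C)(C(C)C)C(C)C)cc1)c1cc(OCc2ccccc2)cc(OCc2ccccc2)c1 | intermediate
4 | (Z)-1-[3,5-bis(benzyloxy)phenyl]-2-[4-(triisopropylsilyloxy)phenyl]ethenyl triflate | O=S(=O)(O/C(=C\c1ccc(O[Si](C(C)C)(C(C)C)C(C)C)cc1)c1cc(OCc2ccccc2)cc(OCc2ccccc2)c1)C(F)(F)F | intermediate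
5 | (E)-alkenyl pinacol boronate (boron cis to the silyloxyphenyl ring) | CC1(C)OB(OC1(C)C)/C(=C\c1ccc(O[Si](C(C)C)(C(C)C)C(C)C)cc1)c1cc(OCc2ccccc2)cc(OCc2ccccc2)c1 | intermediate
6 | 3-bromo-4-hydroxybenzaldehyde | O=Cc1ccc(O)c(Br)c1 | starting material
7 | 3-bromo-4-(triisopropylsilyloxy)benzaldehyde | O=Cc1ccc(O[Si](C(C)C)(C(C)C)C(C)C)c(Br)c1 | intermediate
8 | 3-{(Z)-1-[3,5-bis(benzyloxy)phenyl]-2-[4-(triisopropylsilyloxy)phenyl]ethenyl}-4-(triisopropylsilyloxy)benzaldehyde | O=Cc1ccc(O[Si](C(C)C)(C(C)C)C(C)C)c(c1)/C(=C\c1ccc(O[Si](C(C)C)(C(C)C)C(C)C)cc1)c1cc(OCc2ccccc2)cc(OCc2ccccc2)c1 | intermediate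
9 | 2,2-dibromoethenyl analogue of 8 | BrC(Br)=Cc1ccc(O[Si](C(C)C)(C(C)C)C(C)C)c(c1)/C(=C\c1ccc(O[Si](C(C)C)(C(C)C)C(C)C)cc1)c1cc(OCc2ccccc2)cc(OCc2ccccc2)c1 | intermediate
10 | (1Z,3Z)-2-bromodiene, tris-silyl ether (bromine cis to the central ring) | Br/C(=C\c1ccc(O[Si](C(C)C)(C(C)C)C(C)C)c(c1)/C(=C\c1ccc(O[Si](C(C)C)(C(C)C)C(C)C)cc1)c1cc(OCc2ccccc2)cc(OCc2ccccc2)c1)/C(=C\c1ccc(O[Si](C(C)C)(C(C)C)C(C)C)cc1)c1cc(OCc2ccccc2)cc(OCc2ccccc2)c1 | intermediate
11 | 3,5-bis(benzyloxy)phenylboronic acid | OB(O)c1cc(OCc2ccccc2)cc(OCc2ccccc2)c1 | starting material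
12 | (1E,3Z)-2,3-diaryl diene, tris-silyl ether (central ring cis to the C2 aryl) | c1ccc(cc1)COc1cc(OCc2ccccc2)cc(c1)/C(=C\c1ccc(O[Si](C(C)C)(C(C)C)C(C)C)c(c1)/C(=C\c1ccc(O[Si](C(C)C)(C(C)C)C(C)C)cc1)c1cc(OCc2ccccc2)cc(OCc2ccccc2)c1)/C(=C\c1ccc(O[Si](C(C)C)(C(C)C)C(C)C)cc1)c1cc(OCc2ccccc2)cc(OCc2ccccc2)c1 | intermediate
13 | 2-{(Z)-1-[3,5-bis(benzyloxy)phenyl]-2-(4-hydroxyphenyl)ethenyl}-4-{(1E,3Z)-2,3-bis[3,5-bis(benzyloxy)phenyl]-4-(4-hydroxyphenyl)buta-1,3-dien-1-yl}phenol | c1ccc(cc1)COc1cc(OCc2ccccc2)cc(c1)/C(=C\c1ccc(O)c(c1)/C(=C\c1ccc(O)cc1)c1cc(OCc2ccccc2)cc(OCc2ccccc2)c1)/C(=C\c1ccc(O)cc1)c1cc(OCc2ccccc2)cc(OCc2ccccc2)c1 | intermediate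
14 | 4-[(2S,3S)-3-[3,5-bis(benzyloxy)phenyl]-5-{(1E,3Z)-2,3-bis[3,5-bis(benzyloxy)phenyl]-4-(4-hydroxyphenyl)buta-1,3-dien-1-yl}-2,3-dihydro-1-benzofuran-2-yl]phenol | c1ccc(cc1)COc1cc(OCc2ccccc2)cc(c1)/C(=C\c1ccc2c(c1)[C@H](c1cc(OCc3ccccc3)cc(OCc3ccccc3)c1)[C@@H](c1ccc(O)cc1)O2)/C(=C\c1ccc(O)cc1)c1cc(OCc2ccccc2)cc(OCc2ccccc2)c1 | intermediate
15 | (1Z,2R,3R)-indane / (2S,3S)-dihydrobenzofuran hexabenzyl ether of the target | Oc1ccc([C@@H]2c3c(OCc4ccccc4)cc(OCc4ccccc4)cc3/C(=C\c3ccc4c(c3)[C@H](c3cc(OCc5ccccc5)cc(OCc5ccccc5)c3)[C@@H](c3ccc(O)cc3)O4)[C@H]2c2cc(OCc3ccccc3)cc(OCc3ccccc3)c2)cc1 | intermediate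
16 | CNP0184753.4 | Oc1ccc([C@@H]2c3c(O)cc(O)cc3/C(=C\c3ccc4c(c3)[C@H](c3cc(O)cc(O)c3)[C@@H](c3ccc(O)cc3)O4)[C@H]2c2cc(O)cc(O)c2)cc1 | target

**Step count and risks**

Total step count: 11. Longest linear sequence: 10 steps (1 → 3 → 4 → 5 → 8 → 9 → 10 → 12 → 13 → 15 → 16; step 4 is the side branch).

Step 10 is the most likely to fail. Before the central phenol is capped it can itself tautomerise to a quinone methide and scramble the benzylidene geometry; the Friedel–Crafts closure may be slow; and the sense and level of induction of both closures are untested, with the first acid still present during the second stage. The fallback closes the dihydrofuran ring before the benzylidene bond exists and decouples the two inductions. It sets out from 9: Bu4NF/AcOH gives the diphenol 1,1-dibromoalkene F1. The chiral acid (enantiomer chosen for the drawn configuration) at 0 °C closes it to the (2S,3S)-dihydrobenzofuran dibromoalkene F2, where no alkene geometry can be lost. Coupling with 5 under the step 7 conditions gives the bromodiene F3, coupling with 11 under the step 8 conditions gives the mono-silyl diene F4, and Bu4NF/AcOH returns to the route at 14. Isolated 14 is then closed to 15 with the second-stage acid alone. This costs two extra steps.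

Step 7 is the second risk: the boronate 5 is α,β-diaryl-substituted, so transmetalation may be slow and mono-selectivity or conversion poor. The fallback changes the nucleophile to tin and needs no base. It sets out from 4: Pd(PPh3)4, (Me3Sn)2 and LiCl in THF at 60 °C give the (Z)-alkenyltrimethylstannane F5. Stille coupling of F5 with 9 (Pd2(dba)3, tri(2-furyl)phosphine, toluene, 100 °C), again selective for the bromine trans to the aryl group, comes back to the route at 10.

Step 11 is the third risk: the Lewis acid may isomerise the acid-sensitive benzylidene bond to the more stable E isomer. The fallback accepts this and corrects the geometry with light. It sets out from 15: the debenzylation is run to completion and any (1E)-isomer of the target F6 in the product is irradiated at 365 nm in degassed methanol at −20 °C, where the more twisted Z isomer is enriched in the photostationary state. F6 is recycled after chromatography, and the fallback comes back to the route at 16.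

**Further compounds**

F1 | step 10 | 4-(2,2-dibromoethenyl)-2-{(Z)-1-[3,5-bis(benzyloxy)phenyl]-2-(4-hydroxyphenyl)ethenyl}phenol | BrC(Br)=Cc1ccc(O)c(c1)/C(=C\c1ccc(O)cc1)c1cc(OCc2ccccc2)cc(OCc2ccccc2)c1
F2 | step 10 | 4-[(2S,3S)-3-[3,5-bis(benzyloxy)phenyl]-5-(2,2-dibromoethenyl)-2,3-dihydro-1-benzofuran-2-yl]phenol | BrC(Br)=Cc1ccc2c(c1)[C@H](c1cc(OCc3ccccc3)cc(OCc3ccccc3)c1)[C@@H](c1ccc(O)cc1)O2
F3 | step 10 | 4-[(2S,3S)-3-[3,5-bis(benzyloxy)phenyl]-5-{(1Z,3Z)-2-bromo-3-[3,5-bis(benzyloxy)phenyl]-4-[4-(triisopropylsilyloxy)phenyl]buta-1,3-dien-1-yl}-2,3-dihydro-1-benzofuran-2-yl]phenol | Br/C(=C\c1ccc2c(c1)[C@H](c1cc(OCc3ccccc3)cc(OCc3ccccc3)c1)[C@@H](c1ccc(O)cc1)O2)/C(=C\c1ccc(O[Si](C(C)C)(C(C)C)C(C)C)cc1)c1cc(OCc2ccccc2)cc(OCc2ccccc2)c1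
F4 | step 10 | mono-triisopropylsilyl ether of 14 (silyl group on the dienyl 4-hydroxyphenyl ring) | c1ccc(cc1)COc1cc(OCc2ccccc2)cc(c1)/C(=C\c1ccc2c(c1)[C@H](c1cc(OCc3ccccc3)cc(OCc3ccccc3)c1)[C@@H](c1ccc(O)cc1)O2)/C(=C\c1ccc(O[Si](C(C)C)(C(C)C)C(C)C)cc1)c1cc(OCc2ccccc2)cc(OCc2ccccc2)c1
F5 | step 7 | {(Z)-1-[3,5-bis(benzyloxy)phenyl]-2-[4-(triisopropylsilyloxy)phenyl]ethenyl}trimethylstannane | C[Sn](C)(C)/C(=C\c1ccc(O[Si](C(C)C)(C(C)C)C(C)C)cc1)c1cc(OCc2ccccc2)cc(OCc2ccccc2)c1
F6 | step 11 | (1E,2R,3R)-isomer of 16 with the (2S,3S)-dihydrobenzofuran unchanged | Oc1ccc([C@@H]2c3c(O)cc(O)cc3/C(=C/c3ccc4c(c3)[C@H](c3cc(O)cc(O)c3)[C@@H](c3ccc(O)cc3)O4)[C@H]2c2cc(O)cc(O)c2)cc1
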